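**Retrosynthetic overview**

1. Target atom labels used below: C1 = CH–O-angelate, C2 = CH2, C3 = CH–O-isovalerate, C4 = quaternary C(CH3), C5 = bridgehead CH next to the ketone, C6 = C=O, C7 = vinyl CH, C8 = =C(CH3), C9 = second bridgehead CH, C10 = cyclobutane CH, C11 = C(CH3)2.
2. Enabling feature: bond C4–C9 is both a cyclobutane bond (ring C4–C5–C10–C9) and allylic to C7=C8, and C4 is fully substituted. The cyclohexenone ring C4–C5–C6–C7–C8–C9 is therefore the [1,3]-shift isomer of a 2-vinylcyclobutanone C4–C5–C6–C7 (vinyl C8=C9 on C7), which is the crossed ketene [2+2] adduct of a cycloheptene.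
3. Disconnections: C1–O angelate (last); C4–C9 by thermal [1,3] carbon shift (four- to six-membered ring expansion that also closes the cyclobutane); C5–C6 and C4–C7 by intramolecular vinylketene–alkene [2+2]; the ketene by Wolff rearrangement of a (Z)-enoyl diazomethane.
4. Cycloheptene (C1–C5, C10, C11) by ring-closing metathesis at C4=C5; the anti C3-isovalerate/C1-hydroxyl pair by Evans–Tishchenko reduction; C2–C3 by boron aldol to methacrolein; C10–C11 by iridium-catalysed asymmetric allylic alkylation.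
5. Ring order: seven-membered carbocycle first; then, in one operation, six-membered carbocycle C5–C10 plus cyclobutanone, followed by expansion to the cyclohexenone with closure of the cyclobutane.

Key step: step 14

Assumption: the sense of induction in the two reagent-controlled steps (3 and 5) is taken from the usual models for these ligand and reagent families; if either runs the other way, the mirror-image ligand or reagent is used and nothing else changes.

**Route**

Step 1
Reactants: 1 (E)-but-2-ene-1,4-diol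
Product: 2 (E)-4-[(4-methoxybenzyl)oxy]but-2-en-1-ol
Conditions: NaH (0.5 equiv), 4-methoxybenzyl chloride (0.5 equiv), Bu4NI (cat.), THF/DMF, 0 → 25 °C
Reagents that add atoms: 4-methoxybenzyl chloride, COc1ccc(CCl)cc1
Why: Williamson ether synthesis on the monoalkoxide; with the symmetrical diol in excess the mono-ether should dominate and the E alkene is untouched.

Step 2
Reactants: 2 (E)-4-[(4-methoxybenzyl)oxy]but-2-en-1-ol
Product: 3 (E)-4-[(4-methoxybenzyl)oxy]but-2-en-1-yl methyl carbonate
Conditions: ClCO2Me, pyridine, CH2Cl2, 0 °C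
Reagents that add atoms: methyl chloroformate, COC(=O)Cl
Why: O-acylation with a chloroformate gives the allylic carbonate that ionises under iridium catalysis; no stereocentre is involved.

Step 3
Reactants: 3 (E)-4-[(4-methoxybenzyl)oxy]but-2-en-1-yl methyl carbonate; 4 1-methoxy-2-methyl-1-(trimethylsilyloxy)prop-1-ene
Product: 5 methyl (3S)-3-{[(4-methoxybenzyl)oxy]methyl}-2,2-dimethylpent-4-enoate
Conditions: [Ir(cod)Cl]2 (2 mol%), (R)-binaphthol-derived N,N-bis[(R)-1-phenylethyl]phosphoramidite (4 mol%), n-PrNH2 (activation), THF, 25 °C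
Reagents that add atoms: none
Why: Iridium-catalysed branched-selective asymmetric allylic alkylation with a silyl ketene acetal as ester enolate equivalent: methoxide released on decarboxylation frees the enolate, which attacks the substituted allyl terminus to form C10–C11 next to the new quaternary carbon, and the phosphoramidite ligand sets C10 (3S).

Step 4
Reactants: 5 methyl (3S)-3-{[(4-methoxybenzyl)oxy]methyl}-2,2-dimethylpent-4-enoate
Product: 7 (4S)-4-{[(4-methoxybenzyl)oxy]methyl}-3,3-dimethylhex-5-en-2-one, via alpha-silyl ketone 6 (not isolated)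
Conditions: Me3SiCH2Li (2.2 equiv), pentane/THF, 0 → 25 °C; then MeOH, 25 °C
Reagents that add atoms: (trimethylsilyl)methyllithium, [Li]C[Si](C)(C)C
Why: Ester-to-methyl-ketone conversion through an alpha-silyl ketone: addition stops at the ketone stage because the product is held as its enolate, and methanolysis then removes silicon; C10 is not touched.

Step 5
Reactants: 7 (4S)-4-{[(4-methoxybenzyl)oxy]methyl}-3,3-dimethylhex-5-en-2-one; 8 2-methylprop-2-enal
Product: 11 (3R,7S)-3-hydroxy-7-{[(4-methoxybenzyl)oxy]methyl}-2,6,6-trimethylnona-1,8-dien-5-one, via boron enolate 9 (not isolated), via boron aldolate 10 (not isolated)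
Conditions: (−)-Ipc2BCl (1.3 equiv), Et3N, Et2O, 0 °C; then 8, −78 → −20 °C; then H2O2, MeOH, pH 7 buffer, 0 °C
Reagents that add atoms: none
Why: Boron-mediated aldol reaction of a methyl ketone: the only enolisable side of 7 gives the diisopinocampheylboron enolate, which adds to the aldehyde through a chair transition state in which the isopinocampheyl groups select the aldehyde face and set C3 (3R); the minor C3 epimer is a diastereomer and should be removable by chromatography.

Step 6
Reactants: 11 (3R,7S)-3-hydroxy-7-{[(4-methoxybenzyl)oxy]methyl}-2,6,6-trimethylnona-1,8-dien-5-one; 12 3-methylbutanal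
Product: 13 (3R,5R,7S)-5-hydroxy-7-{[(4-methoxybenzyl)oxy]methyl}-2,6,6-trimethylnona-1,8-dien-3-yl 3-methylbutanoate
Conditions: SmI2 (20 mol%), 12 (4 equiv), THF, −10 °C
Reagents that add atoms: none
Why: Evans–Tishchenko reduction: the samarium-bound hemiacetal formed from the C3 hydroxyl and 12 delivers hydride intramolecularly to the C1 ketone, which sets C1 (R, anti to C3), leaves the isovalerate on the C3 oxygen and leaves the C1 hydroxyl free.

Step 7
Reactants: 13 (3R,5R,7S)-5-hydroxy-7-{[(4-methoxybenzyl)oxy]methyl}-2,6,6-trimethylnona-1,8-dien-3-yl 3-methylbutanoate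
Product: 14 (3R,5R,7S)-5-[(tert-butyldimethylsilyl)oxy]-7-{[(4-methoxybenzyl)oxy]methyl}-2,6,6-trimethylnona-1,8-dien-3-yl 3-methylbutanoate
Conditions: TBSOTf, 2,6-lutidine, CH2Cl2, −78 → 0 °C
Reagents that add atoms: tert-butyldimethylsilyl trifluoromethanesulfonate, CC(C)(C)[Si](C)(C)OS(=O)(=O)C(F)(F)F
Why: Silylation of the hindered secondary alcohol with the silyl triflate; the ether must survive diazomethane, the ketene and 180 °C and is removed by fluoride at the end.

Step 8
Reactants: 14 (3R,5R,7S)-5-[(tert-butyldimethylsilyl)oxy]-7-{[(4-methoxybenzyl)oxy]methyl}-2,6,6-trimethylnona-1,8-dien-3-yl 3-methylbutanoate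
Product: 15 (1R,4S,6R)-6-[(tert-butyldimethylsilyl)oxy]-4-{[(4-methoxybenzyl)oxy]methyl}-2,5,5-trimethylcyclohept-2-en-1-yl 3-methylbutanoate
Conditions: second-generation Grubbs catalyst RuCl2(=CHPh)(PCy3)(H2IMes) (5 mol%), PhMe (0.005 M), 80 °C
Reagents that add atoms: none
Why: Ring-closing metathesis between the isopropenyl and vinyl groups closes the seven-membered ring and forms the trisubstituted C4=C5 alkene, driven by dilution and loss of ethene; no stereocentre changes (ring: CH2O-PMB cis to OTBS, ester trans to both).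

Step 9
Reactants: 15 (1R,4S,6R)-6-[(tert-butyldimethylsilyl)oxy]-4-{[(4-methoxybenzyl)oxy]methyl}-2,5,5-trimethylcyclohept-2-en-1-yl 3-methylbutanoate
Product: 16 (1R,4S,6R)-6-[(tert-butyldimethylsilyl)oxy]-4-(hydroxymethyl)-2,5,5-trimethylcyclohept-2-en-1-yl 3-methylbutanoate
Conditions: DDQ, CH2Cl2/pH 7 buffer, 0 °C
Reagents that add atoms: none
Why: Oxidative cleavage of the 4-methoxybenzyl ether (hydride abstraction, then hydrolysis of the oxocarbenium ion); silyl ether, ester and the trisubstituted alkene are inert.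

Step 10
Reactants: 16 (1R,4S,6R)-6-[(tert-butyldimethylsilyl)oxy]-4-(hydroxymethyl)-2,5,5-trimethylcyclohept-2-en-1-yl 3-methylbutanoate
Product: 17 (1R,4S,6R)-6-[(tert-butyldimethylsilyl)oxy]-4-formyl-2,5,5-trimethylcyclohept-2-en-1-yl 3-methylbutanoate
Conditions: Dess–Martin periodinane, NaHCO3, CH2Cl2, 0 °C; used at once
Reagents that add atoms: none
Why: Dess–Martin oxidation under buffered, non-basic conditions should give the beta,gamma-unsaturated aldehyde without epimerisation at C10 or migration of the alkene into conjugation.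

Step 11
Reactants: 17 (1R,4S,6R)-6-[(tert-butyldimethylsilyl)oxy]-4-formyl-2,5,5-trimethylcyclohept-2-en-1-yl 3-methylbutanoate
Product: 18 (1R,4R,6R)-6-[(tert-butyldimethylsilyl)oxy]-4-[(1Z)-2-iodoprop-1-en-1-yl]-2,5,5-trimethylcyclohept-2-en-1-yl 3-methylbutanoate
Conditions: EtPPh3I, n-BuLi, THF, 25 °C; I2, −78 °C; NaN(SiMe3)2, −20 °C; then 17, −78 → −20 °C
Reagents that add atoms: ethyltriphenylphosphonium iodide, CC[P+](c1ccccc1)(c1ccccc1)c1ccccc1.[I-]; iodine, II
Why: Stork–Zhao-type Wittig olefination with the alpha-iodoethylidene ylide gives the (Z)-2-iodoalkene (iodine cis to C10) under kinetic control at −78 °C, where the weakly basic ylide should add to the aldehyde faster than it enolises it, so C10 is kept.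

Step 12
Reactants: 18 (1R,4R,6R)-6-[(tert-butyldimethylsilyl)oxy]-4-[(1Z)-2-iodoprop-1-en-1-yl]-2,5,5-trimethylcyclohept-2-en-1-yl 3-methylbutanoate
Product: 19 (1R,4R,6R)-6-[(tert-butyldimethylsilyl)oxy]-4-[(1Z)-2-carboxyprop-1-en-1-yl]-2,5,5-trimethylcyclohept-2-en-1-yl 3-methylbutanoate
Conditions: Pd(OAc)2 (5 mol%), dppf (10 mol%), CO (1 atm), Et3N, DMF/H2O (4:1), 50 °C
Reagents that add atoms: carbon monoxide, [C-]#[O+]; water, O
Why: Palladium-catalysed hydroxycarbonylation: oxidative addition of the alkenyl iodide to zerovalent palladium, CO insertion and hydrolysis of the acyl–palladium species proceed with retention of alkene geometry, giving the (Z)-acid with the carboxyl (C6) cis to C10.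

Step 13
Reactants: 19 (1R,4R,6R)-6-[(tert-butyldimethylsilyl)oxy]-4-[(1Z)-2-carboxyprop-1-en-1-yl]-2,5,5-trimethylcyclohept-2-en-1-yl 3-methylbutanoate
Product: 21 (1R,4R,6R)-6-[(tert-butyldimethylsilyl)oxy]-4-[(1Z)-4-diazo-2-methyl-3-oxobut-1-en-1-yl]-2,5,5-trimethylcyclohept-2-en-1-yl 3-methylbutanoate, via acid chloride 20 (not isolated)
Conditions: 1-chloro-N,N,2-trimethylprop-1-en-1-amine, CH2Cl2, 0 °C; then CH2N2 (excess), Et2O, 0 °C
Reagents that add atoms: diazomethane, C=[N+]=[N-]
Why: Arndt–Eistert-type acylation of diazomethane: the neutral chloroenamine makes the acid chloride without acid or base that could isomerise the (Z)-enoyl group, and a second equivalent of diazomethane takes up HCl; the diazo carbon becomes C7.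

Step 14
Reactants: 21 (1R,4R,6R)-6-[(tert-butyldimethylsilyl)oxy]-4-[(1Z)-4-diazo-2-methyl-3-oxobut-1-en-1-yl]-2,5,5-trimethylcyclohept-2-en-1-yl 3-methylbutanoate
Product: 24 (1R,2S,4R,6R,7R,8R)-4-[(tert-butyldimethylsilyl)oxy]-3,3,7,11-tetramethyl-9-oxotricyclo[5.4.0.0(2,8)]undec-10-en-6-yl 3-methylbutanoate, via vinylketene 22 (not isolated), via cyclobutanone 23 (not isolated)
Conditions: hν (350 nm), degassed 1,2-dichlorobenzene (0.005 M, base-washed glassware), 25 °C; then 180 °C
Reagents that add atoms: none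
Why: Light expels N2 and the (Z)-alkenyl group migrates with retention (Wolff rearrangement) to give vinylketene 22 with C7 cis to C10. Its C6=C7 bond then adds across C4=C5 in a thermal ketene–alkene [2+2] cycloaddition in the crossed mode known for vinylketenes held on a three-atom tether: C6 bonds to the less substituted C5, which closes the six-membered carbocycle C5–C6–C7–C8–C9–C10 through the tether, and C7 bonds to the fully substituted C4, which closes the cyclobutanone C4–C5–C6–C7. The alkene reacts suprafacially and only on the face that carries the C10 side chain, so C10 alone sets C5, C4 and C7. At 180 °C cyclobutanone 23 should undergo the [1,3] carbon shift of a vinylcyclobutane, the reaction type that racemises alpha-pinene on heating: the strained C7–C4 bond (allylic to C8=C9, alpha to C6=O, tertiary at C4) opens to a dienoxyl/tertiary-alkyl diradical that recloses at the other allyl terminus C9, which lies as close to C4 as C7 does. This is the ring expansion: the four-membered ketone ring C4–C5–C6–C7 takes up C8 and C9 to become the cyclohexenone ring C4–C5–C6–C7–C8–C9, the cyclobutane C4–C5–C10–C9 closes by 1,4-diradical recombination, C9 is set by the cage, and C4 keeps its configuration because it stays bonded to C3 and C5 and can only swing across the same face. The step needs reclosure at C9 instead of C7 and reclosure instead of hydrogen transfer; 24 is the conjugated enone and the expected thermodynamic sink, 23 re-enters the diradical until consumed while 24 should do so far more slowly, cycloreversion of 23 to the ketene only returns 23, and the C3 ester lies on the face away from the migrating bond.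

Step 15
Reactants: 24 (1R,2S,4R,6R,7R,8R)-4-[(tert-butyldimethylsilyl)oxy]-3,3,7,11-tetramethyl-9-oxotricyclo[5.4.0.0(2,8)]undec-10-en-6-yl 3-methylbutanoate
Product: 25 (1R,2S,4R,6R,7R,8R)-4-hydroxy-3,3,7,11-tetramethyl-9-oxotricyclo[5.4.0.0(2,8)]undec-10-en-6-yl 3-methylbutanoate
Conditions: HF·pyridine, pyridine, THF, 0 → 25 °C
Reagents that add atoms: none
Why: Fluoride cleavage of the silyl ether with buffered HF–pyridine; enone, ester and cyclobutane are stable to it and no base is present that could move the acyl group.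

Step 16
Reactants: 25 (1R,2S,4R,6R,7R,8R)-4-hydroxy-3,3,7,11-tetramethyl-9-oxotricyclo[5.4.0.0(2,8)]undec-10-en-6-yl 3-methylbutanoate; 26 (2Z)-2-methylbut-2-enoic acid
Product: 27 (1R,2S,4R,6R,7R,8R)-3,3,7,11-tetramethyl-6-[(3-methylbutanoyl)oxy]-9-oxotricyclo[5.4.0.0(2,8)]undec-10-en-4-yl (2Z)-2-methylbut-2-enoate
Conditions: 26, 2,4,6-Cl3C6H2COCl, Et3N, PhMe, 25 °C; then 25, 80 °C
Reagents that add atoms: none
Why: Yamaguchi-type esterification through the mixed 2,4,6-trichlorobenzoic anhydride without a nucleophilic amine catalyst, the established way to make angelates of hindered alcohols without Z-to-E isomerisation to the tiglate; no stereocentre changes.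

**Compound list**

1 | (E)-but-2-ene-1,4-diol | OC/C=C/CO | starting material
2 | (E)-4-[(4-methoxybenzyl)oxy]but-2-en-1-ol | COc1ccc(COC/C=C/CO)cc1 | intermediate
3 | (E)-4-[(4-methoxybenzyl)oxy]but-2-en-1-yl methyl carbonate | COC(=O)OC/C=C/COCc1ccc(OC)cc1 | intermediate
4 | 1-methoxy-2-methyl-1-(trimethylsilyloxy)prop-1-ene | COC(O[Si](C)(C)C)=C(C)C | starting material
5 | methyl (3S)-3-{[(4-methoxybenzyl)oxy]methyl}-2,2-dimethylpent-4-enoate | COC(=O)C(C)(C)[C@@H](COCc1ccc(OC)cc1)C=C | intermediate
6 | (4S)-4-{[(4-methoxybenzyl)oxy]methyl}-3,3-dimethyl-1-(trimethylsilyl)hex-5-en-2-one | C[Si](C)(C)CC(=O)C(C)(C)[C@@H](COCc1ccc(OC)cc1)C=C | intermediate (not isolated)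
7 | (4S)-4-{[(4-methoxybenzyl)oxy]methyl}-3,3-dimethylhex-5-en-2-one | CC(=O)C(C)(C)[C@@H](COCc1ccc(OC)cc1)C=C | intermediate
8 | 2-methylprop-2-enal (methacrolein) | CC(=C)C=O | starting material
9 | diisopinocampheylboron enolate of 7 (boron on the C1 oxygen, C1=C2 double bond) | C=C(OB([C@@H]1C[C@@H]2C[C@H]([C@H]1C)C2(C)C)[C@@H]1C[C@@H]2C[C@H]([C@H]1C)C2(C)C)C(C)(C)[C@@H](COCc1ccc(OC)cc1)C=C | intermediate (not isolated)
10 | diisopinocampheylboron aldolate of 11 (boron on the C3 oxygen) | C=C(C)[C@H](OB([C@@H]1C[C@@H]2C[C@H]([C@H]1C)C2(C)C)[C@@H]1C[C@@H]2C[C@H]([C@H]1C)C2(C)C)CC(=O)C(C)(C)[C@@H](COCc1ccc(OC)cc1)C=C | intermediate (not isolated)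
11 | (3R,7S)-3-hydroxy-7-{[(4-methoxybenzyl)oxy]methyl}-2,6,6-trimethylnona-1,8-dien-5-one | C=C(C)[C@H](O)CC(=O)C(C)(C)[C@@H](COCc1ccc(OC)cc1)C=C | intermediate
12 | 3-methylbutanal | CC(C)CC=O | starting material
13 | (3R,5R,7S)-5-hydroxy-7-{[(4-methoxybenzyl)oxy]methyl}-2,6,6-trimethylnona-1,8-dien-3-yl 3-methylbutanoate | C=C(C)[C@H](OC(=O)CC(C)C)C[C@@H](O)C(C)(C)[C@@H](COCc1ccc(OC)cc1)C=C | intermediate
14 | (3R,5R,7S)-5-[(tert-butyldimethylsilyl)oxy]-7-{[(4-methoxybenzyl)oxy]methyl}-2,6,6-trimethylnona-1,8-dien-3-yl 3-methylbutanoate | C=C(C)[C@H](OC(=O)CC(C)C)C[C@@H](O[Si](C)(C)C(C)(C)C)C(C)(C)[C@@H](COCc1ccc(OC)cc1)C=C | intermediate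
15 | (1R,4S,6R)-6-[(tert-butyldimethylsilyl)oxy]-4-{[(4-methoxybenzyl)oxy]methyl}-2,5,5-trimethylcyclohept-2-en-1-yl 3-methylbutanoate | CC1=C[C@H](COCc2ccc(OC)cc2)C(C)(C)[C@H](O[Si](C)(C)C(C)(C)C)C[C@H]1OC(=O)CC(C)C | intermediate
16 | (1R,4S,6R)-6-[(tert-butyldimethylsilyl)oxy]-4-(hydroxymethyl)-2,5,5-trimethylcyclohept-2-en-1-yl 3-methylbutanoate | CC1=C[C@H](CO)C(C)(C)[C@H](O[Si](C)(C)C(C)(C)C)C[C@H]1OC(=O)CC(C)C | intermediate
17 | (1R,4S,6R)-6-[(tert-butyldimethylsilyl)oxy]-4-formyl-2,5,5-trimethylcyclohept-2-en-1-yl 3-methylbutanoate | CC1=C[C@H](C=O)C(C)(C)[C@H](O[Si](C)(C)C(C)(C)C)C[C@H]1OC(=O)CC(C)C | intermediate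
18 | (1R,4R,6R)-6-[(tert-butyldimethylsilyl)oxy]-4-[(1Z)-2-iodoprop-1-en-1-yl]-2,5,5-trimethylcyclohept-2-en-1-yl 3-methylbutanoate | CC1=C[C@H](/C=C(/C)I)C(C)(C)[C@H](O[Si](C)(C)C(C)(C)C)C[C@H]1OC(=O)CC(C)C | intermediate
19 | (1R,4R,6R)-6-[(tert-butyldimethylsilyl)oxy]-4-[(1Z)-2-carboxyprop-1-en-1-yl]-2,5,5-trimethylcyclohept-2-en-1-yl 3-methylbutanoate | CC1=C[C@H](/C=C(/C)C(O)=O)C(C)(C)[C@H](O[Si](C)(C)C(C)(C)C)C[C@H]1OC(=O)CC(C)C | intermediate
20 | (1R,4R,6R)-6-[(tert-butyldimethylsilyl)oxy]-4-[(1Z)-3-chloro-2-methyl-3-oxoprop-1-en-1-yl]-2,5,5-trimethylcyclohept-2-en-1-yl 3-methylbutanoate | CC1=C[C@H](/C=C(/C)C(Cl)=O)C(C)(C)[C@H](O[Si](C)(C)C(C)(C)C)C[C@H]1OC(=O)CC(C)C | intermediate (not isolated)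
21 | (1R,4R,6R)-6-[(tert-butyldimethylsilyl)oxy]-4-[(1Z)-4-diazo-2-methyl-3-oxobut-1-en-1-yl]-2,5,5-trimethylcyclohept-2-en-1-yl 3-methylbutanoate | CC1=C[C@H](/C=C(/C)C(=O)C=[N+]=[N-])C(C)(C)[C@H](O[Si](C)(C)C(C)(C)C)C[C@H]1OC(=O)CC(C)C | intermediate
22 | (1R,4S,6R)-6-[(tert-butyldimethylsilyl)oxy]-2,5,5-trimethyl-4-[(1Z)-2-methyl-4-oxobuta-1,3-dien-1-yl]cyclohept-2-en-1-yl 3-methylbutanoate (vinylketene) | CC1=C[C@H](/C=C(/C)C=C=O)C(C)(C)[C@H](O[Si](C)(C)C(C)(C)C)C[C@H]1OC(=O)CC(C)C | intermediate (not isolated)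
23 | tricyclic 2-vinylcyclobutanone: 5-[(tert-butyldimethylsilyl)oxy]-2,6,6,9-tetramethyl-11-oxotricyclo[5.4.0.0(2,10)]undec-8-en-3-yl 3-methylbutanoate (C6=O bonded to C5 and C7, bond C4–C7, alkene C8=C9; configuration at C1, C3, C4, C5, C10 as in 24) | CC(C)(C)[Si](C)(C)O[C@@H]1C[C@@H](OC(=O)CC(C)C)[C@@]2(C)[C@@H]3C(=O)[C@H]2C(C)=C[C@@H]3C1(C)C | intermediate (not isolated)
24 | (1R,2S,4R,6R,7R,8R)-4-[(tert-butyldimethylsilyl)oxy]-3,3,7,11-tetramethyl-9-oxotricyclo[5.4.0.0(2,8)]undec-10-en-6-yl 3-methylbutanoate | CC(C)(C)[Si](C)(C)O[C@@H]1C[C@@H](OC(=O)CC(C)C)[C@@]2(C)[C@@H]3C(=O)C=C(C)[C@H]2[C@@H]3C1(C)C | intermediate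
25 | (1R,2S,4R,6R,7R,8R)-4-hydroxy-3,3,7,11-tetramethyl-9-oxotricyclo[5.4.0.0(2,8)]undec-10-en-6-yl 3-methylbutanoate | O[C@@H]1C[C@@H](OC(=O)CC(C)C)[C@@]2(C)[C@@H]3C(=O)C=C(C)[C@H]2[C@@H]3C1(C)C | intermediate
26 | (2Z)-2-methylbut-2-enoic acid (angelic acid) | C/C=C(/C)C(O)=O | starting material
27 | (1R,2S,4R,6R,7R,8R)-3,3,7,11-tetramethyl-6-[(3-methylbutanoyl)oxy]-9-oxotricyclo[5.4.0.0(2,8)]undec-10-en-4-yl (2Z)-2-methylbut-2-enoate (CNP0240547.2) | C/C=C(/C)C(=O)O[C@@H]1C[C@@H](OC(=O)CC(C)C)[C@@]2(C)[C@@H]3C(=O)C=C(C)[C@H]2[C@@H]3C1(C)C | target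

**Summary**

Total step count: 16. Longest linear sequence: 16 steps (1 → 27; 4, 8, 12 and 26 enter as purchased reagents).

**Steps most likely to fail**

Step 14 (key step). What may go wrong: the diradical may transfer hydrogen and give ring-opened fused dienones instead of reclosing at C9, reclosure may return only to C7, or the ketene may drain into its fused [2+2] isomer. The fallback sets out from 21 and comes back at 24. The reaction is stopped after the photochemical stage at 25 °C and cyclobutanone 23 is isolated. C4 is then moved by a stepwise ionic relay in place of the thermal homolysis: Me2AlCl, CH2Cl2, −78 → −40 °C. Coordination of aluminium to C6=O should ionise the C7–C4 bond to an aluminium dienolate and a tertiary C4 cation. The carbonyl oxygen of the neighbouring C3 isovalerate captures this cation as a dioxolanylium ion from the face opposite the departing C7; this anchimeric assistance is meant to suppress proton loss. The dienolate then reopens the ion at C4 through its gamma-carbon C9 on the face that C7 has left, giving 24. This fallback makes no compound outside the list (F0).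

Step 3. What may go wrong: poor branched-to-linear selectivity or poor enantioselectivity when an aliphatic, oxygen-bearing allyl carbonate meets a fully substituted enolate. The fallback sets out from 2 and comes back at 7, using a sigmatropic rearrangement in place of metal–allyl chemistry. Alcohol 2 is acylated with isobutyryl chloride and pyridine to give (E)-4-[(4-methoxybenzyl)oxy]but-2-en-1-yl 2-methylpropanoate F1. Enantioselective Ireland–Claisen rearrangement of its boron ketene acetal (a chiral B-bromo-1,3,2-diazaborolidine derived from a 1,2-diphenylethylenediamine bis-sulfonamide, Et3N, CH2Cl2, −78 → 4 °C) forms the same C10–C11 bond through a chair transition state and gives (3S)-3-{[(4-methoxybenzyl)oxy]methyl}-2,2-dimethylpent-4-enoic acid F2. If selectivity falls short, the acid is resolved as its 1-phenylethylammonium salt. MeLi (2.2 equiv, Et2O, 0 °C) converts F2 directly into methyl ketone 7.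

Step 16. What may go wrong: incomplete acylation of the hindered C1 hydroxyl next to the quaternary C11, and Z-to-E isomerisation of the activated angeloyl group to the tiglate. The fallback sets out from 25 and comes back at 27, building the angelate double bond on the ester. Alcohol 25 is esterified with 2-[bis(2,2,2-trifluoroethoxy)phosphoryl]propanoic acid (DCC, DMAP, CH2Cl2), an acid that cannot isomerise, to give (1R,2S,4R,6R,7R,8R)-3,3,7,11-tetramethyl-6-[(3-methylbutanoyl)oxy]-9-oxotricyclo[5.4.0.0(2,8)]undec-10-en-4-yl 2-[bis(2,2,2-trifluoroethoxy)phosphoryl]propanoate F3. Still–Gennari olefination with acetaldehyde (KN(SiMe3)2, 18-crown-6, THF, −78 °C) then forms the (Z)-2-methylbut-2-enoate 27.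

**Further compounds**

F0 | step 14 | none | none
F1 | step 3 | (E)-4-[(4-methoxybenzyl)oxy]but-2-en-1-yl 2-methylpropanoate | CC(C)C(=O)OC/C=C/COCc1ccc(OC)cc1
F2 | step 3 | (3S)-3-{[(4-methoxybenzyl)oxy]methyl}-2,2-dimethylpent-4-enoic acid | OC(=O)C(C)(C)[C@@H](COCc1ccc(OC)cc1)C=C
F3 | step 16 | (1R,2S,4R,6R,7R,8R)-3,3,7,11-tetramethyl-6-[(3-methylbutanoyl)oxy]-9-oxotricyclo[5.4.0.0(2,8)]undec-10-en-4-yl 2-[bis(2,2,2-trifluoroethoxy)phosphoryl]propanoate (both epimers at the phosphonate carbon) | CC(C(=O)O[C@@H]1C[C@@H](OC(=O)CC(C)C)[C@@]2(C)[C@@H]3C(=O)C=C(C)[C@H]2[C@@H]3C1(C)C)P(=O)(OCC(F)(F)F)OCC(F)(F)F
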